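The aryl ketal carbon C2 is made by oxidation, not by isomerisation of a benzofuran ketone or by flavone–flavan coupling. C2 bears a 4-hydroxyphenyl ring and is β to the C4 ketone, whose ring A offers an ortho-phenol (O1). DDQ turns the 4-hydroxyphenyl group of a trans-2-aryl-3-aroyl-2,3-dihydrobenzofuran into a para-quinone methide with C2 as methide carbon; the aroyl phenol adds to it, closing the pyranone ring (O1–C2) cis to C3. One asymmetric C–H insertion therefore controls the ketal pair: it sets C2–H, C3 is equilibrated trans to it, C2 is then erased and rebuilt from C3. The precursor is a flavan-fused dihydrobenzofuran aryl ketone.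

Key step: step 16

Remark (numbering): the target is numbered as a biflavonoid (chromanone half O1, C2 = ketal carbon, C3, C4 = C=O, ring A, B ring primed; flavan half double-primed, its B ring triple-primed); tricyclic intermediates are named as 3,4,8,9-tetrahydro-2H-furo[2,3-h]chromenes, in which C2 is the flavan carbon, C8 the future ketal carbon C2 and C9 the future C3.

Remark (assumption): Rh2(S-PTTL)4 is assumed to give the (8R,9S) cis ester 13 in step 10; if its sense of induction on this substrate is the opposite, Rh2(R-PTTL)4 is used with no other change.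

Step 1
Reactants: 1 4-(methoxymethoxy)benzaldehyde
Product: 2 [4-(methoxymethoxy)phenyl]methanol
Conditions: NaBH4, MeOH, 0 °C
Reagents that add atoms: none
Why: Borohydride reduction of the aldehyde to the benzylic alcohol is fast at 0 °C and leaves the MOM acetal untouched; no stereocentre is formed.

Step 2
Reactants: 3 2,4,6-trihydroxybenzaldehyde; 2 [4-(methoxymethoxy)phenyl]methanol
Product: 4 2,6-dihydroxy-4-{[4-(methoxymethoxy)benzyl]oxy}benzaldehyde
Conditions: PPh3, DIAD, THF, 0 °C to rt
Reagents that add atoms: none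
Why: Mitsunobu etherification should alkylate only the 4-OH, the most acidic phenol and the only one not chelated to the formyl group, so that the future O7″ receives the benzylic CH2 that later becomes the ketal carbon.

Step 3
Reactants: 4 2,6-dihydroxy-4-{[4-(methoxymethoxy)benzyl]oxy}benzaldehyde
Product: 5 2-(benzyloxy)-6-hydroxy-4-{[4-(methoxymethoxy)benzyl]oxy}benzaldehyde
Conditions: BnBr (1.05 equiv), K2CO3, acetone, reflux
Reagents that add atoms: benzyl bromide BrCc1ccccc1
Why: Williamson ether synthesis with one equivalent of benzyl bromide should stop at the mono-benzyl ether because the remaining ortho-OH is hydrogen-bonded to the aldehyde and far less nucleophilic.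

Step 4
Reactants: 5 2-(benzyloxy)-6-hydroxy-4-{[4-(methoxymethoxy)benzyl]oxy}benzaldehyde; 6 1-[4-(benzyloxy)phenyl]ethan-1-one
Product: 7 (E)-3-[2-(benzyloxy)-6-hydroxy-4-{[4-(methoxymethoxy)benzyl]oxy}phenyl]-1-[4-(benzyloxy)phenyl]prop-2-en-1-one
Conditions: KOH (50% aq.), EtOH, rt
Reagents that add atoms: none
Why: Claisen–Schmidt aldol condensation of the acetophenone enolate with the aldehyde and E1cB dehydration gives the thermodynamically favoured E-enone, and the MOM and benzyl ethers are stable to hydroxide.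

Step 5
Reactants: 7 the (E)-chalcone
Product: 8 3-[2-(benzyloxy)-6-hydroxy-4-{[4-(methoxymethoxy)benzyl]oxy}phenyl]-1-[4-(benzyloxy)phenyl]propan-1-one
Conditions: H2 (1 atm), RhCl(PPh3)3 (5 mol%), THF/EtOH, rt
Reagents that add atoms: none
Why: Homogeneous hydrogenation with Wilkinson's catalyst saturates the disubstituted enone C=C without touching the aryl ketone or the benzyl ethers, which heterogeneous Pd would cleave.

Step 6
Reactants: 8 the dihydrochalcone
Product: 9 (S)-3-[2-(benzyloxy)-6-hydroxy-4-{[4-(methoxymethoxy)benzyl]oxy}phenyl]-1-[4-(benzyloxy)phenyl]propan-1-ol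
Conditions: RuCl(p-cymene)[(S,S)-TsDPEN] (1 mol%), HCO2Na, H2O–DMF, 40 °C
Reagents that add atoms: none
Why: Noyori asymmetric transfer hydrogenation of the aryl alkyl ketone with the (S,S)-TsDPEN ligand should deliver hydride to the face that gives the (S)-carbinol, and the near-neutral formate medium avoids acid-promoted cyclisation of the phenol onto the benzylic alcohol.

Step 7
Reactants: 9 the (S)-carbinol
Product: 10 (R)-5-(benzyloxy)-2-[4-(benzyloxy)phenyl]-7-{[4-(methoxymethoxy)benzyl]oxy}chromane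
Conditions: PPh3, DIAD, THF, 0 °C
Reagents that add atoms: none
Why: Intramolecular Mitsunobu etherification closes the pyran ring by SN2 attack of the phenol on the activated carbinol with inversion, so that the (S)-alcohol gives the (R)-configured flavan C2.

Step 8
Reactants: 10 the (R)-flavan
Product: 11 (R)-5-(benzyloxy)-2-[4-(benzyloxy)phenyl]-8-iodo-7-{[4-(methoxymethoxy)benzyl]oxy}chromane
Conditions: NIS (1.05 equiv), CH2Cl2, −20 °C
Reagents that add atoms: N-iodosuccinimide O=C1CCC(=O)N1I
Why: Electrophilic aromatic iodination of the trioxygenated ring should go to C8, which is flanked by the ring oxygen, in preference to C6, which is flanked by two benzylic ethers, as in the C8 halogenation of O-benzylated flavan-3-ols.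

Step 9
Reactants: 11 the 8-iodoflavan
Product: 12 ethyl 2-diazo-2-[(R)-5-(benzyloxy)-2-[4-(benzyloxy)phenyl]-7-{[4-(methoxymethoxy)benzyl]oxy}chroman-8-yl]acetate
Conditions: ethyl diazoacetate, Pd(PPh3)4 (5 mol%), Bu4NBr, Et3N, MeCN, 45 °C
Reagents that add atoms: ethyl diazoacetate CCOC(=O)C=[N+]=[N-]
Why: Palladium-catalysed cross-coupling of the aryl iodide with the C–H bond of ethyl diazoacetate (oxidative addition, base-assisted transfer of the diazo ester to palladium, reductive elimination) should give the aryldiazoacetate with the diazo group intact.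

Step 10
Reactants: 12 the aryldiazoacetate
Product: 14 ethyl (2R,8R,9R)-5-(benzyloxy)-2-[4-(benzyloxy)phenyl]-8-[4-(methoxymethoxy)phenyl]-3,4,8,9-tetrahydro-2H-furo[2,3-h]chromene-9-carboxylate (8,9-trans), via cis-ester 13 (not isolated)
Conditions: Rh2(S-PTTL)4 (1 mol%), toluene, −60 °C; then NaOEt (0.2 equiv), EtOH, rt
Reagents that add atoms: none
Why: Rhodium(II)-carbenoid intramolecular 1,5-C–H insertion into the electron-rich benzylic ether CH2 closes the dihydrofuran ring, the chiral carboxylate ligands choosing the diastereotopic C–H and thereby setting C8 (cis ester 13), after which ethoxide epimerises only the acidic C9 to the more stable 8,9-trans ester, so that C9 is fixed relative to the non-epimerisable C8.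

Step 11
Reactants: 14 the trans ester
Product: 15 (2R,8R,9R)-5-(benzyloxy)-2-[4-(benzyloxy)phenyl]-8-[4-(methoxymethoxy)phenyl]-3,4,8,9-tetrahydro-2H-furo[2,3-h]chromene-9-carbaldehyde
Conditions: DIBAL-H (1.1 equiv), CH2Cl2, −78 °C; Rochelle salt
Reagents that add atoms: none
Why: Partial reduction of the ester with one equivalent of DIBAL-H at −78 °C stops at the aluminium hemiacetal, which gives the aldehyde on work-up; C8 is untouched and the 8,9-trans arrangement is the thermodynamic one.

Step 12
Reactants: 16 3,5-bis(benzyloxy)phenol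
Product: 17 1,3-bis(benzyloxy)-5-(methoxymethoxy)benzene
Conditions: MOMCl, i-Pr2NEt, CH2Cl2, 0 °C to rt
Reagents that add atoms: chloromethyl methyl ether COCCl
Why: O-Alkylation of the phenol with MOMCl and a hindered amine base installs the acetal that directs the lithiation of the next step and later unveils O1.

Step 13
Reactants: 17 1,3-bis(benzyloxy)-5-(methoxymethoxy)benzene; 15 the trans aldehyde
Product: 19 [2,4-bis(benzyloxy)-6-(methoxymethoxy)phenyl][(2R,8R,9S)-5-(benzyloxy)-2-[4-(benzyloxy)phenyl]-8-[4-(methoxymethoxy)phenyl]-3,4,8,9-tetrahydro-2H-furo[2,3-h]chromen-9-yl]methanol (both carbinol epimers), via aryllithium 18 (not isolated)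
Conditions: 17 (1.5 equiv), n-BuLi, TMEDA, THF, −20 °C; then 15, −78 °C; H2O
Reagents that add atoms: none
Why: Directed ortho-metalation places lithium between the MOM ether and a benzyl ether (the better-coordinating MOM group directs), and the aryllithium adds to the aldehyde at −78 °C faster than it enolises it; the new carbinol centre is formed without control and is removed in step 14.

Step 14
Reactants: 19 the diaryl carbinol
Product: 20 [2,4-bis(benzyloxy)-6-(methoxymethoxy)phenyl][(2R,8R,9R)-5-(benzyloxy)-2-[4-(benzyloxy)phenyl]-8-[4-(methoxymethoxy)phenyl]-3,4,8,9-tetrahydro-2H-furo[2,3-h]chromen-9-yl]methanone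
Conditions: IBX, DMSO, rt
Reagents that add atoms: none
Why: IBX oxidation of the secondary benzylic alcohol gives the aryl ketone under neutral conditions that neither enolise C9 nor open the β-aryloxy ketone by elimination.

Step 15
Reactants: 20 the bis-MOM ketone
Product: 21 [2,4-bis(benzyloxy)-6-hydroxyphenyl][(2R,8R,9R)-5-(benzyloxy)-2-[4-(benzyloxy)phenyl]-8-(4-hydroxyphenyl)-3,4,8,9-tetrahydro-2H-furo[2,3-h]chromen-9-yl]methanone
Conditions: NaHSO4·SiO2, CH2Cl2, rt
Reagents that add atoms: none
Why: Mild heterogeneous Brønsted acid cleaves the two phenolic MOM acetals by way of the methoxymethyl cation, while the benzyl ethers, the cyclic benzylic ethers and the C9 centre should survive.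

Step 16
Reactants: 21 the trans bis-phenol ketone
Product: 23 (2S,3S,2″R)-5,7,5″,4‴-tetra-O-benzyl ether of the target (free 4′-OH; cis-fused ketal), via quinone methide 22 (not isolated)
Conditions: DDQ (1.05 equiv), CH2Cl2, −20 to 0 °C
Reagents that add atoms: none
Why: DDQ forms a charge-transfer complex with the only free para-substituted phenol and removes hydride from the para-benzylic, α-oxygenated C8–H, giving the neutral para-quinone methide 22 in which C8 (the future ketal carbon C2) is the methide carbon; the ortho-phenol of the C9 aroyl group then adds 1,6 to this carbon and ring B rearomatises. The closest known reaction type is the DDQ-mediated oxidative cyclisation of 4-hydroxyphenyl alkanes and benzylic ethers through quinone methides or oxocarbenium ions that a neighbouring hydroxyl group captures (oxidative flavan and acetal formation). The pyranone ring closes in a 6-exo-trig mode on the exocyclic C=C bond of the quinone methide, and the new O1–C2 bond completes the ketal. C2 is planar in 22, so its configuration is dictated only by C3 (old C9, untouched): the phenol is tied to C3 through the C4 carbonyl and can reach only the face of C2 syn to C4, which gives the cis-fused (2S,3S) pair, a trans fusion onto the flat dihydrobenzofuran being prohibitively strained. The step needs capture to outrun loss of the acidic C3–H (tautomerisation to the aromatic 3-aroylbenzofuran) and needs DDQ to select the free phenol over the p-benzyloxyphenyl ether C–H at flavan C2 and the flavan C4–H2; the six-membered intramolecular capture, the absence of base (DDQH2 precipitates from CH2Cl2), one equivalent of oxidant and low temperature should secure both. Because the ketal is expected to be less stable than its benzofuran isomer, it is formed here in an irreversible, downhill redox event (rearomatisation of ring B) and not by an equilibrium.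

Step 17
Reactants: 23 the tetra-O-benzyl ketal
Product: 24 target CNP0179743.1
Conditions: H2 (1 atm), 10% Pd/C, EtOAc–THF, rt
Reagents that add atoms: none
Why: Hydrogenolysis of the four benzyl aryl ethers over Pd/C proceeds under neutral conditions, which avoid the base- or acid-induced opening of the ketal to the benzofuran, and the hindered tertiary ketal C–O bonds and the flavan C2″–O bond should be cleaved much more slowly than the primary benzyl ethers.

Compound list

1 | 4-(methoxymethoxy)benzaldehyde | COCOc1ccc(C=O)cc1 | starting material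
2 | [4-(methoxymethoxy)phenyl]methanol | COCOc1ccc(CO)cc1 | intermediate
3 | 2,4,6-trihydroxybenzaldehyde | O=Cc1c(O)cc(O)cc1O | starting material
4 | 2,6-dihydroxy-4-{[4-(methoxymethoxy)benzyl]oxy}benzaldehyde | O=Cc1c(O)cc(OCc2ccc(OCOC)cc2)cc1O | intermediate
5 | 2-(benzyloxy)-6-hydroxy-4-{[4-(methoxymethoxy)benzyl]oxy}benzaldehyde | O=Cc1c(O)cc(OCc2ccc(OCOC)cc2)cc1OCc1ccccc1 | intermediate
6 | 1-[4-(benzyloxy)phenyl]ethan-1-one | CC(=O)c1ccc(OCc2ccccc2)cc1 | starting material
7 | (E)-3-[2-(benzyloxy)-6-hydroxy-4-{[4-(methoxymethoxy)benzyl]oxy}phenyl]-1-[4-(benzyloxy)phenyl]prop-2-en-1-one | O=C(/C=C/c1c(O)cc(OCc2ccc(OCOC)cc2)cc1OCc1ccccc1)c1ccc(OCc2ccccc2)cc1 | intermediate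
8 | 3-[2-(benzyloxy)-6-hydroxy-4-{[4-(methoxymethoxy)benzyl]oxy}phenyl]-1-[4-(benzyloxy)phenyl]propan-1-one | O=C(CCc1c(O)cc(OCc2ccc(OCOC)cc2)cc1OCc1ccccc1)c1ccc(OCc2ccccc2)cc1 | intermediate
9 | (S)-3-[2-(benzyloxy)-6-hydroxy-4-{[4-(methoxymethoxy)benzyl]oxy}phenyl]-1-[4-(benzyloxy)phenyl]propan-1-ol | O[C@@H](CCc1c(O)cc(OCc2ccc(OCOC)cc2)cc1OCc1ccccc1)c1ccc(OCc2ccccc2)cc1 | intermediate
10 | (R)-5-(benzyloxy)-2-[4-(benzyloxy)phenyl]-7-{[4-(methoxymethoxy)benzyl]oxy}chromane | COCOc1ccc(COc2cc(OCc3ccccc3)c3c(c2)O[C@@H](c2ccc(OCc4ccccc4)cc2)CC3)cc1 | intermediate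
11 | (R)-5-(benzyloxy)-2-[4-(benzyloxy)phenyl]-8-iodo-7-{[4-(methoxymethoxy)benzyl]oxy}chromane | COCOc1ccc(COc2cc(OCc3ccccc3)c3c(c2I)O[C@@H](c2ccc(OCc4ccccc4)cc2)CC3)cc1 | intermediate
12 | ethyl 2-diazo-2-[(R)-5-(benzyloxy)-2-[4-(benzyloxy)phenyl]-7-{[4-(methoxymethoxy)benzyl]oxy}chroman-8-yl]acetate | COCOc1ccc(COc2cc(OCc3ccccc3)c3c(c2C(=[N+]=[N-])C(=O)OCC)O[C@@H](c2ccc(OCc4ccccc4)cc2)CC3)cc1 | intermediate
13 | ethyl (2R,8R,9S)-5-(benzyloxy)-2-[4-(benzyloxy)phenyl]-8-[4-(methoxymethoxy)phenyl]-3,4,8,9-tetrahydro-2H-furo[2,3-h]chromene-9-carboxylate (8,9-cis) | CCOC(=O)[C@@H]1[C@H](c2ccc(OCOC)cc2)Oc2cc(OCc3ccccc3)c3c(c21)O[C@@H](c1ccc(OCc2ccccc2)cc1)CC3 | intermediate (not isolated)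
14 | ethyl (2R,8R,9R)-5-(benzyloxy)-2-[4-(benzyloxy)phenyl]-8-[4-(methoxymethoxy)phenyl]-3,4,8,9-tetrahydro-2H-furo[2,3-h]chromene-9-carboxylate (8,9-trans) | CCOC(=O)[C@H]1[C@H](c2ccc(OCOC)cc2)Oc2cc(OCc3ccccc3)c3c(c21)O[C@@H](c1ccc(OCc2ccccc2)cc1)CC3 | intermediate
15 | (2R,8R,9R)-5-(benzyloxy)-2-[4-(benzyloxy)phenyl]-8-[4-(methoxymethoxy)phenyl]-3,4,8,9-tetrahydro-2H-furo[2,3-h]chromene-9-carbaldehyde | O=C[C@H]1[C@H](c2ccc(OCOC)cc2)Oc2cc(OCc3ccccc3)c3c(c21)O[C@@H](c1ccc(OCc2ccccc2)cc1)CC3 | intermediate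
16 | 3,5-bis(benzyloxy)phenol | Oc1cc(OCc2ccccc2)cc(OCc2ccccc2)c1 | starting material
17 | 1,3-bis(benzyloxy)-5-(methoxymethoxy)benzene | COCOc1cc(OCc2ccccc2)cc(OCc2ccccc2)c1 | intermediate
18 | [2,4-bis(benzyloxy)-6-(methoxymethoxy)phenyl]lithium | [Li]c1c(OCOC)cc(OCc2ccccc2)cc1OCc1ccccc1 | intermediate (not isolated)
19 | [2,4-bis(benzyloxy)-6-(methoxymethoxy)phenyl][(2R,8R,9S)-5-(benzyloxy)-2-[4-(benzyloxy)phenyl]-8-[4-(methoxymethoxy)phenyl]-3,4,8,9-tetrahydro-2H-furo[2,3-h]chromen-9-yl]methanol (both carbinol epimers) | OC(c1c(OCOC)cc(OCc2ccccc2)cc1OCc1ccccc1)[C@H]1[C@H](c2ccc(OCOC)cc2)Oc2cc(OCc3ccccc3)c3c(c21)O[C@@H](c1ccc(OCc2ccccc2)cc1)CC3 | intermediate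
20 | [2,4-bis(benzyloxy)-6-(methoxymethoxy)phenyl][(2R,8R,9R)-5-(benzyloxy)-2-[4-(benzyloxy)phenyl]-8-[4-(methoxymethoxy)phenyl]-3,4,8,9-tetrahydro-2H-furo[2,3-h]chromen-9-yl]methanone | O=C(c1c(OCOC)cc(OCc2ccccc2)cc1OCc1ccccc1)[C@H]1[C@H](c2ccc(OCOC)cc2)Oc2cc(OCc3ccccc3)c3c(c21)O[C@@H](c1ccc(OCc2ccccc2)cc1)CC3 | intermediate
21 | [2,4-bis(benzyloxy)-6-hydroxyphenyl][(2R,8R,9R)-5-(benzyloxy)-2-[4-(benzyloxy)phenyl]-8-(4-hydroxyphenyl)-3,4,8,9-tetrahydro-2H-furo[2,3-h]chromen-9-yl]methanone | O=C(c1c(O)cc(OCc2ccccc2)cc1OCc1ccccc1)[C@H]1[C@H](c2ccc(O)cc2)Oc2cc(OCc3ccccc3)c3c(c21)O[C@@H](c1ccc(OCc2ccccc2)cc1)CC3 | intermediate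
22 | 4-[(2R,9R)-9-[2,4-bis(benzyloxy)-6-hydroxybenzoyl]-5-(benzyloxy)-2-[4-(benzyloxy)phenyl]-2,3,4,9-tetrahydro-8H-furo[2,3-h]chromen-8-ylidene]cyclohexa-2,5-dien-1-one (para-quinone methide) | O=C(c1c(O)cc(OCc2ccccc2)cc1OCc1ccccc1)[C@H]1C(=C2C=CC(=O)C=C2)Oc2cc(OCc3ccccc3)c3c(c21)O[C@@H](c1ccc(OCc2ccccc2)cc1)CC3 | intermediate (not isolated)
23 | (2S,3S,2″R)-5,7,5″,4‴-tetra-O-benzyl ether of the target: cis-fused ketal with C3 bonded to flavan C8″ and C2 bonded to O1 and flavan O7″, free 4′-OH | O=C1c2c(OCc3ccccc3)cc(OCc3ccccc3)cc2O[C@@]2(c3ccc(O)cc3)Oc3cc(OCc4ccccc4)c4c(c3[C@@H]12)O[C@@H](c1ccc(OCc2ccccc2)cc1)CC4 | intermediate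
24 | CNP0179743.1: (2S,3S,2″R)-5,7,4′,5″,4‴-pentahydroxy flavanone–flavan dimer linked C3–C8″ and C2–O–C7″ | O=C1c2c(O)cc(O)cc2O[C@@]2(c3ccc(O)cc3)Oc3cc(O)c4c(c3[C@@H]12)O[C@@H](c1ccc(O)cc1)CC4 | target

Total step count: 17
Longest linear sequence: 16 steps (steps 1–11 and 13–17, from 1 to 24; step 12 is a one-step side branch)

Steps most likely to fail

Step 16 (key step). What may go wrong is that the quinone methide 22 loses its acidic C3 proton and tautomerises to the aromatic 3-aroylbenzofuran before the phenol adds, or that DDQ attacks the electron-rich flavan ring; either way both centres of the ketal pair would be lost. The fallback postpones the C4 ketone, so that C3–H is not α to a carbonyl while the quinone methide exists. It sets out from carbinol 19. The two MOM groups are removed (NaHSO4·SiO2, CH2Cl2, rt) to give [2,4-bis(benzyloxy)-6-hydroxyphenyl][(2R,8R,9S)-5-(benzyloxy)-2-[4-(benzyloxy)phenyl]-8-(4-hydroxyphenyl)-3,4,8,9-tetrahydro-2H-furo[2,3-h]chromen-9-yl]methanol F1. DDQ (CH2Cl2, −20 °C) should then convert this, through the same quinone-methide capture, into the C4 carbinol analogue of 23, (2S,3S,2″R)-5,7,5″,4‴-tetra-O-benzyl-4-hydroxy ketal F2 (both C4 epimers). Oxidation of the benzylic carbinol (MnO2, CH2Cl2, rt) brings the material back to the route at 23.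

Step 10. What may go wrong is poor facial control, or dimerisation of the carbenoid, with a doubly ortho-substituted aryl carbenoid, so that C8, the centre from which the ketal pair is relayed, is not set by the catalyst. The fallback gives up catalyst control and uses the fixed flavan centre as a resolving handle. It sets out from 12: insertion with achiral Rh2(OAc)4 (CH2Cl2, rt) followed by NaOEt epimerisation gives the two trans esters, which are diastereomers of each other. Chromatography separates 14 from ethyl (2R,8S,9S)-5-(benzyloxy)-2-[4-(benzyloxy)phenyl]-8-[4-(methoxymethoxy)phenyl]-3,4,8,9-tetrahydro-2H-furo[2,3-h]chromene-9-carboxylate F3, and the route continues from 14.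

Step 9. What may go wrong is slow oxidative addition at the hindered, electron-rich iodide together with decomposition of the diazo ester (carbene dimers, reduction of the iodide). The fallback builds the arylacetate first and introduces the diazo group afterwards. It sets out from 11: palladium-catalysed coupling with the Reformatsky reagent BrZnCH2CO2Et (Pd(dba)2, Q-Phos, THF, rt to 60 °C) gives ethyl 2-[(R)-5-(benzyloxy)-2-[4-(benzyloxy)phenyl]-7-{[4-(methoxymethoxy)benzyl]oxy}chroman-8-yl]acetate F4, and Regitz diazo transfer (p-ABSA, DBU, MeCN, 0 °C) returns to the route at 12.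

Further compounds
F1 | step 16 | [2,4-bis(benzyloxy)-6-hydroxyphenyl][(2R,8R,9S)-5-(benzyloxy)-2-[4-(benzyloxy)phenyl]-8-(4-hydroxyphenyl)-3,4,8,9-tetrahydro-2H-furo[2,3-h]chromen-9-yl]methanol (both carbinol epimers) | OC(c1c(O)cc(OCc2ccccc2)cc1OCc1ccccc1)[C@H]1[C@H](c2ccc(O)cc2)Oc2cc(OCc3ccccc3)c3c(c21)O[C@@H](c1ccc(OCc2ccccc2)cc1)CC3
F2 | step 16 | (2S,3S,2″R)-5,7,5″,4‴-tetra-O-benzyl-4-hydroxy ketal, the C4 carbinol analogue of 23 (both C4 epimers) | OC1c2c(OCc3ccccc3)cc(OCc3ccccc3)cc2O[C@@]2(c3ccc(O)cc3)Oc3cc(OCc4ccccc4)c4c(c3[C@@H]12)O[C@@H](c1ccc(OCc2ccccc2)cc1)CC4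
F3 | step 10 | ethyl (2R,8S,9S)-5-(benzyloxy)-2-[4-(benzyloxy)phenyl]-8-[4-(methoxymethoxy)phenyl]-3,4,8,9-tetrahydro-2H-furo[2,3-h]chromene-9-carboxylate | CCOC(=O)[C@@H]1[C@@H](c2ccc(OCOC)cc2)Oc2cc(OCc3ccccc3)c3c(c21)O[C@@H](c1ccc(OCc2ccccc2)cc1)CC3
F4 | step 9 | ethyl 2-[(R)-5-(benzyloxy)-2-[4-(benzyloxy)phenyl]-7-{[4-(methoxymethoxy)benzyl]oxy}chroman-8-yl]acetate | COCOc1ccc(COc2cc(OCc3ccccc3)c3c(c2CC(=O)OCC)O[C@@H](c2ccc(OCc4ccccc4)cc2)CC3)cc1
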